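The acid set free cannot leave a closed flask, so I must book it somewhere.

electrophile 20 mM; protonated nucleophile 1.05 equiv; time 1.0 h

    electrophile + nucleophile → acid set free + target (k1 = 3.0 M⁻¹ s⁻¹)
    nucleophile + acid set free ⇌ protonated nucleophile, settled at all times (K2 = 9000 M⁻¹)
    acid set free + free base ⇌ salt of the base (K3 = 97000 M⁻¹, k3 = 0.32 M⁻¹ s⁻¹)
    free base + target ⇌ idle adduct, settled at all times (K4 = 1400 M⁻¹)
    target ⇌ isomer of the product (K5 = 2.1, k5 = 0.0011 s⁻¹)

* the equivalents of free base at which the part of the electrophile that has reacted at 1.0 h is just 90%

- for target the idle adduct is counted in
- the amount of free base is what is sought; it is there from the start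
- run time (flask): 1.0 h

I keep the books in fractions of the charged electrophile, the limiting reagent. Entry one: each reacted unit uses a nucleophile that came off the protonated nucleophile. That leaves one acid behind, and step one sets free another. So each reacted unit books two acids.

Entry two: at balance, free nucleophile equals protonated nucleophile over 9000 M⁻¹ times free acid. The rate of reaction is therefore unreacted electrophile times protonated nucleophile left, over free acid, all divided by a clock. The clock is 9000 M⁻¹ over 3.0 M⁻¹ s⁻¹, or 50.0 min, and it holds no concentration.

Entry three: I round the nucleophile to one equivalent and do not count free nucleophile. In this reckoning with no base, both booked acids stay free, and integrating to 90% gives 11.2 h, longer than the 1.0 h allowed. To finish in time, I assume that free acid stays a fixed share of the reacted fraction, and that share comes to 17.9%.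

Entry four: on that assumption, the rest of the two acids sits as salt. The salt demand, the equivalents of acid that sit as salt at 90% reacted on that assumption, is 1.64. Base in idle adduct or still free comes on top, so my estimate is a charge above 1.64 equivalents.

The forecast gives 0.22 equiv, on this ground: “Only a little base is therefore needed.” That differs from my estimate, which starts at the salt demand of 1.64 equivalents.

The simulation needs 2.24 equiv, which is 10.2 times the forecast. In that flask, 4.27% of the charged base is still free at 1.00 h. The bound base, salt and idle adduct together, is then 2.15. That stands at 1.31 times the salt demand of 1.64.

The numbers are made up; the result is computed.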